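Ring A = cyclohexane C1, C10–C14; ring B = ten-membered carbocycle C1–C10; ring C = γ-lactone C7, C8, C17, C19, O (briarane numbering).
Enabling feature: ring B holds the 2-substituted 1,3-diene C16H2=C5–C4H=C3H with C16 exocyclic. This is the retron of an endo-mode enyne metathesis, so ring B is cut at C3=C4 back to a C5≡C4H alkyne on C6 and a vinyl group on C2, an isomer of the target.
Further cuts, in order: C6–C7 (chloroallenylzinc + C7 aldehyde), C8–C17 (amide enolate + C8 ketone), C8–C9 (1-ethoxyvinyl anion + C9 Weinreb amide), C2–C3 (vinyl Grignard), C1–C14/C10–C11 (Diels–Alder).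
Forward order of rings: A (step 2), C (step 16), oxirane (step 18), B last (step 22).
Stereochemistry: C1/C10 come from one catalytic enantioselective Diels–Alder reaction. The rest is relayed by substrate control: C2, C9, C8/C17 and C7 by Felkin–Anh additions, C6 by an anti-selective cyclic SE2' transition state, and C11–C14 by attack on the ring A face opposite Me-15. The 3Z geometry comes from ring B itself.

Key step: step 22

Assumptions:
- Locants: C1 (Me-15), C2 (O-butyrate), C6 (Cl), C7 (lactone O), C8 (OH), C9 (OAc), C11 (OH, Me-20), C12 (OAc), C13/C14 (oxirane), C17 (Me-18), C19 (lactone C=O).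
- The sense of induction in step 2 is assigned from the usual pre-transition-state model (formyl C–H···O contact, s-trans enal stacked on the neighbouring phenyl ring). Both antipodes of the catalyst precursor are commercial.
- C11 in 4–7 is drawn for the formyl-endo adduct. This centre is erased in step 6.

Step 1
Reactants: 1 pent-1-en-3-one
Product: 2 (Z)-3-(tert-butyldimethylsilyloxy)penta-1,3-diene
Conditions: TBSOTf, Et3N, Et2O, 0 °C
Reagents that add atoms: tert-butyldimethylsilyl triflate CC(C)(C)[Si](C)(C)OS(=O)(=O)C(F)(F)F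
Why: Soft enolisation and O-silylation (silyl enol ether formation) should give the 2-silyloxydiene, the Z enol ether being favoured because the methyl group avoids the vinyl group in the deprotonation transition state.

Step 2
Reactants: 2 silyloxydiene; 3 ethyl (E)-3-methyl-4-oxobut-2-enoate
Product: 4 ethyl 3-(TBSO)-6-formyl-2,6-dimethylcyclohex-3-ene-1-carboxylate (ring A; CHO on C1 trans to CO2Et on C10; target configuration at C1 and C10)
Conditions: (R)-3,3-diphenyl-1-(2-methylphenyl)tetrahydro-1H,3H-pyrrolo[1,2-c][1,3,2]oxazaborole protonated by HN(SO2CF3)2 (20 mol %), CH2Cl2, −78 °C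
Reagents that add atoms: none
Why: Catalytic enantioselective Diels–Alder reaction: the cationic boron Lewis acid binds the formyl group so that C10 becomes the electrophilic terminus and meets the nucleophilic C11 of the 2-silyloxydiene (para rule), the E dienophile fixes CHO and CO2Et trans on ring A, and the catalyst phenyl group lying under the s-trans enal shields one face and so sets C1 and C10.

Step 3
Reactants: 4 formyl ester
Product: 5 C2 allylic alcohol (1-hydroxyallyl group on C1, C2 configured as in the target)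
Conditions: CH2=CHMgBr (1.1 equiv), THF, −78 °C; AcOH quench at −78 °C
Reagents that add atoms: vinylmagnesium bromide C=C[Mg]Br
Why: Grignard 1,2-addition to the non-enolisable neopentyl aldehyde under Felkin–Anh control (C10 as the large group anti to the nucleophile, attack past Me-15) should set C2, and the cold quench keeps the alkoxide from lactonising onto the ester.

Step 4
Reactants: 5 allylic alcohol
Product: 6 C2 O-TBS ether
Conditions: TBSOTf, 2,6-lutidine, CH2Cl2, −78 → 0 °C
Reagents that add atoms: tert-butyldimethylsilyl triflate CC(C)(C)[Si](C)(C)OS(=O)(=O)C(F)(F)F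
Why: Silylation with the silyl triflate protects the hindered C2 carbinol for the basic and organometallic steps that follow, and no stereocentre is touched.

Step 5
Reactants: 6 bis-silyl compound
Product: 7 C12 ketone, C13=C14 enone
Conditions: Pd(OAc)2 (1.05 equiv), MeCN, 23 °C
Reagents that add atoms: none
Why: Saegusa–Ito oxidation: palladation of the silyl enol ether at C13 and β-hydride elimination of H-14 should give the C13=C14 enone regiospecifically.

Step 6
Reactants: 7 enone
Product: 8 cross-conjugated dienyl triflate (C11=C12(OTf)–C13=C14)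
Conditions: KHMDS, THF, −78 °C; PhN(SO2CF3)2, −78 → 0 °C
Reagents that add atoms: N-phenylbis(trifluoromethanesulfonimide) O=S(=O)(N(c1ccccc1)S(=O)(=O)C(F)(F)F)C(F)(F)F
Why: Kinetic deprotonation at C11, the only enolisable position of the enone because C1 is quaternary, gives the cross-conjugated dienolate, which is trapped on oxygen as the enol triflate and thereby erases the C11 centre.

Step 7
Reactants: 8 dienyl triflate
Product: 9 cyclohexa-1,3-diene ester (C11(Me)=C12–C13=C14)
Conditions: Pd(OAc)2 (5 mol %), PPh3 (10 mol %), HCO2H, Et3N, DMF, 60 °C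
Reagents that add atoms: none
Why: Palladium-catalysed formate reduction of an enol triflate (oxidative addition to zerovalent palladium, formate exchange, decarboxylation, reductive elimination) should give the diene without migration of the double bonds.

Step 8
Reactants: 9 diene ester
Product: 10 C9 Weinreb amide
Conditions: MeNH(OMe)·HCl, i-PrMgCl, THF, −20 → 0 °C
Reagents that add atoms: N,O-dimethylhydroxylamine hydrochloride CNOC.Cl
Why: Aminolysis of the ester by the magnesium amide (Weinreb amide synthesis) prepares C9 for a single acylation, and any deprotonation at C10 returns on reprotonation the more stable isomer with the acyl group trans to the large C2 arm.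

Step 9
Reactants: 10 Weinreb amide; 11 ethyl vinyl ether
Product: 13 C9 ketone bearing the 1-ethoxyvinyl group (C8(OEt)=C7H2), via 1-ethoxyvinyllithium 12 (not isolated)
Conditions: 11, t-BuLi, THF, −78 → 0 °C; then 10, −78 °C
Reagents that add atoms: none
Why: Weinreb ketone synthesis: the small sp2 acyl-anion equivalent adds once to the hindered amide because the chelated tetrahedral intermediate survives until work-up, which forms C8–C9 with C8 already at the ketone oxidation level.

Step 10
Reactants: 13 2-ethoxy enone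
Product: 14 C9 carbinol (C9 configured as in the target)
Conditions: DIBAL-H, toluene, −78 °C; Rochelle salt
Reagents that add atoms: none
Why: 1,2-Reduction under Felkin–Anh control: with quaternary C1 anti to the incoming hydride and attack past H-10, hydride reaches the open face of the C9 ketone, which places O-9 on the hindered side as the target demands.

Step 11
Reactants: 14 C9 carbinol
Product: 15 1,3-dihydroxy ketone (C9–OH, C8=O, C7H2OH)
Conditions: OsO4 (2 mol %), NMO (1.05 equiv), acetone/H2O, 0 °C
Reagents that add atoms: N-methylmorpholine N-oxide C[N+]1([O-])CCOCC1; water O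
Why: Catalytic OsO4/NMO dihydroxylation picks the most electron-rich alkene, the enol ether, and the resulting hemiketal loses ethanol to unveil the C8 ketone flanked by O-9 and the new C7 carbinol.

Step 12
Reactants: 15 dihydroxy ketone
Product: 16 O-7,O-9-bis(triethylsilyl) ketone
Conditions: TESOTf, 2,6-lutidine, CH2Cl2, −78 °C
Reagents that add atoms: triethylsilyl triflate CC[Si](CC)(CC)OS(=O)(=O)C(F)(F)F
Why: Silylation gives non-chelating ethers on O-7 and O-9, which is what the next two carbonyl additions need.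

Step 13
Reactants: 16 bis-TES ketone; 17 N,N-dimethylpropanamide
Product: 19 aldol amide with C8 (OTES) and C17 configured as in the target, via lithium Z-enolate 18 (not isolated)
Conditions: 17, LDA, THF, −78 °C; 16, −78 °C; TESOTf, −78 → −20 °C
Reagents that add atoms: triethylsilyl triflate CC[Si](CC)(CC)OS(=O)(=O)C(F)(F)F
Why: Lithium amide-enolate aldol addition to a ketone: polar Felkin–Anh attack anti to the C9–OSi bond and past H-9 should set C8, the Z enolate in a closed Zimmerman–Traxler transition state with the C9 branch equatorial should set C17 (Me-18 syn to O-8), and silylation of the aldolate in the flask blocks retro-aldol cleavage.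

Step 14
Reactants: 19 aldol amide
Product: 20 C7 aldehyde
Conditions: (COCl)2, DMSO, CH2Cl2, −78 → −35 °C; Et3N
Reagents that add atoms: none
Why: Swern oxidation of silyl ethers: the primary triethylsilyl ether is cleaved and oxidised directly by the activated sulfoxide while the secondary and tertiary silyl ethers stay, so that no free γ-hydroxy amide with a C7H2 group can lactonise.

Step 15
Reactants: 20 C7 aldehyde; 21 3-chloro-1-(trimethylsilyl)prop-1-yne
Product: 23 anti chlorohydrin amide (C7–OH and C6–Cl configured as in the target; C5≡C4–SiMe3), via chloroallenylzinc bromide 22 (not isolated)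
Conditions: 21, ZnBr2, LDA, THF, −78 °C; then 20, −78 → −20 °C
Reagents that add atoms: none
Why: Addition of a 3-chloroallenylzinc carbenoid to an aldehyde through a cyclic SE2' transition state gives the anti chlorohydrin (C6 relative to C7), and polar Felkin–Anh attack anti to the C8–OSi bond and past the smaller C17 branch should set C7.

Step 16
Reactants: 23 chlorohydrin amide
Product: 24 γ-lactone diol (ring C closed; C8–OH and C9–OH free)
Conditions: TsOH·H2O (1.5 equiv), THF/H2O (10:1), 23 °C
Reagents that add atoms: none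
Why: Acid hydrolysis of the two triethylsilyl ethers and acid-catalysed lactonisation of the γ-hydroxy amide close ring C on O-7 and not on O-9, because only the O-7 lactone holds its carbon substituents (C6, C9, Me-18) alternately trans, while the hindered C2 silyl ether, the C–Si bond and (no chloride being present) the C6 centre stay.

Step 17
Reactants: 24 lactone diol
Product: 25 tetraol (new cis-diol at C11/C12, on the face opposite Me-15)
Conditions: OsO4 (5 mol %), NMO (1.1 equiv), acetone/H2O, 0 °C
Reagents that add atoms: N-methylmorpholine N-oxide C[N+]1([O-])CCOCC1; water O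
Why: OsO4/NMO dihydroxylation should take the trisubstituted, most electron-rich C11=C12 bond of the diene from the face opposite the pseudoaxial Me-15 and the C9 branch, which sets C11 and C12.

Step 18
Reactants: 25 tetraol
Product: 26 13,14-epoxy tetraol (oxirane cis to O-12)
Conditions: VO(acac)2 (5 mol %), t-BuOOH, CH2Cl2, 0 °C
Reagents that add atoms: tert-butyl hydroperoxide CC(C)(C)OO
Why: Hydroxyl-directed epoxidation: the vanadium tert-butylperoxo complex bound to O-12 delivers oxygen to C13=C14 cis to O-12, also the face opposite Me-15, and leaves the vinyl group and the alkyne untouched.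

Step 19
Reactants: 26 epoxy tetraol
Product: 27 9,12-diacetate
Conditions: Ac2O, DMAP, pyridine, CH2Cl2, 23 °C
Reagents that add atoms: acetic anhydride CC(=O)OC(C)=O
Why: DMAP-catalysed acylation esterifies the two secondary alcohols (O-9, O-12) and leaves the tertiary alcohols on C8 and C11 free.

Step 20
Reactants: 27 diacetate
Product: 28 C2 alcohol with terminal C5≡C4H alkyne
Conditions: TBAF, AcOH (1:1), THF, 0 → 23 °C
Reagents that add atoms: none
Why: Buffered fluoride cleaves the O–Si bond at C2 and the alkynyl C–Si bond in one operation, acetic acid keeping the medium from causing acetate migration or loss of HCl.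

Step 21
Reactants: 28 C2 alcohol
Product: 29 C2 butyrate, the open enyne isomer of the target
Conditions: (n-PrCO)2O, DMAP, Et3N, CH2Cl2, 23 °C
Reagents that add atoms: butyric anhydride CCCC(=O)OC(=O)CCC
Why: DMAP-catalysed acylation of the only remaining secondary alcohol installs the butyrate.

Step 22
Reactants: 29 enyne
Product: 31 CNP0114058.1, via triene 30 (not isolated)
Conditions: (H2IMes)(PCy3)Cl2Ru=CHPh (second-generation Grubbs catalyst, 15 mol %), ethylene (1 atm), CH2Cl2, 23 °C; then Ar sparge, toluene (1 mM), 80 °C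
Reagents that add atoms: ethylene C=C
Why: The ruthenium methylidene formed under ethylene adds to the terminal C5≡C4H alkyne and gives, through a ruthenacyclobutene and a vinylcarbene that is released by ethylene, the 2-substituted butadiene 30 (enyne cross-metathesis), whose C4H=CH2 end undergoes ring-closing metathesis with the C3H=CH2 vinyl group on C2 once ethylene is swept out. The closest known reaction type is the ethylene-mediated, formally endo-mode macrocyclic ring-closing enyne metathesis that delivers 1,3-dienes with an exocyclic methylene group. Only ring B is closed, by C3=C4 bond formation between two monosubstituted alkene termini (ten-membered, endo mode with respect to the alkyne; C16 comes from ethylene and the two terminal CH2 groups leave as ethylene). No sp3 centre is made or touched; the one new stereoelement, the 3Z geometry, is controlled by ring B itself, since the eight remaining ring atoms, pinned by the trans fusion to ring A (C1/C10) and by the trans-substituted lactone (C7/C8), span a Z alkene conjugated to the C5 methylene with less strain than an E alkene, and the reversible catalyst should funnel material to the more stable ring. The step needs three selectivities: mode selectivity (ten- versus nine-membered ring), secured by the ethylene relay and the inertness of the 1,1-disubstituted C5=C16 bond; chemoselectivity, secured because the ring A alkene is already the oxirane so that 29 holds only the two reacting π systems; and cyclisation over oligomerisation, secured by 1 mM dilution and the gauche, diequatorial arms on C1 and C10.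

Compound list
1 | pent-1-en-3-one | C=CC(=O)CC | starting material
2 | (Z)-3-(tert-butyldimethylsilyloxy)penta-1,3-diene | C=C/C(O[Si](C)(C)C(C)(C)C)=C/C | intermediate
3 | ethyl (E)-3-methyl-4-oxobut-2-enoate | CCOC(=O)/C=C(\C)C=O | starting material
4 | ethyl 3-(TBSO)-6-formyl-2,6-dimethylcyclohex-3-ene-1-carboxylate; CHO (C1) trans to CO2Et (C10), Me-20 cis to CHO | O=C[C@@]1(C)CC=C(O[Si](C)(C)C(C)(C)C)[C@@H](C)[C@@H]1C(=O)OCC | intermediate
5 | C2 allylic alcohol from 4 | C=C[C@H](O)[C@@]1(C)CC=C(O[Si](C)(C)C(C)(C)C)[C@@H](C)[C@@H]1C(=O)OCC | intermediate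
6 | C2 O-TBS ether of 5 | C=C[C@H](O[Si](C)(C)C(C)(C)C)[C@@]1(C)CC=C(O[Si](C)(C)C(C)(C)C)[C@@H](C)[C@@H]1C(=O)OCC | intermediate
7 | C12-oxo C13=C14 enone | C=C[C@H](O[Si](C)(C)C(C)(C)C)[C@@]1(C)C=CC(=O)[C@@H](C)[C@@H]1C(=O)OCC | intermediate
8 | C12 dienyl triflate | C=C[C@H](O[Si](C)(C)C(C)(C)C)[C@@]1(C)C=CC(OS(=O)(=O)C(F)(F)F)=C(C)[C@@H]1C(=O)OCC | intermediate
9 | cyclohexa-1,3-diene ethyl ester | C=C[C@H](O[Si](C)(C)C(C)(C)C)[C@@]1(C)C=CC=C(C)[C@@H]1C(=O)OCC | intermediate
10 | C9 N-methoxy-N-methylamide | C=C[C@H](O[Si](C)(C)C(C)(C)C)[C@@]1(C)C=CC=C(C)[C@@H]1C(=O)N(C)OC | intermediate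
11 | ethyl vinyl ether | C=COCC | starting material
12 | 1-ethoxyvinyllithium | [Li]C(=C)OCC | intermediate
13 | C9 ketone with 1-ethoxyvinyl group | C=C[C@H](O[Si](C)(C)C(C)(C)C)[C@@]1(C)C=CC=C(C)[C@@H]1C(=O)C(=C)OCC | intermediate
14 | C9 carbinol with 1-ethoxyvinyl group | C=C[C@H](O[Si](C)(C)C(C)(C)C)[C@@]1(C)C=CC=C(C)[C@@H]1[C@H](O)C(=C)OCC | intermediate
15 | C7,C9-dihydroxy C8 ketone | C=C[C@H](O[Si](C)(C)C(C)(C)C)[C@@]1(C)C=CC=C(C)[C@@H]1[C@H](O)C(=O)CO | intermediate
16 | O-7,O-9-bis-TES C8 ketone | C=C[C@H](O[Si](C)(C)C(C)(C)C)[C@@]1(C)C=CC=C(C)[C@@H]1[C@H](O[Si](CC)(CC)CC)C(=O)CO[Si](CC)(CC)CC | intermediate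
17 | N,N-dimethylpropanamide | CCC(=O)N(C)C | starting material
18 | lithium (Z)-enolate of 17 | [Li+].C/C=C(\[O-])N(C)C | intermediate
19 | aldol amide, O-7,O-8,O-9-tris-TES | C=C[C@H](O[Si](C)(C)C(C)(C)C)[C@@]1(C)C=CC=C(C)[C@@H]1[C@H](O[Si](CC)(CC)CC)[C@@](O[Si](CC)(CC)CC)(CO[Si](CC)(CC)CC)[C@@H](C)C(=O)N(C)C | intermediate
20 | C7 aldehyde | C=C[C@H](O[Si](C)(C)C(C)(C)C)[C@@]1(C)C=CC=C(C)[C@@H]1[C@H](O[Si](CC)(CC)CC)[C@@](O[Si](CC)(CC)CC)(C=O)[C@@H](C)C(=O)N(C)C | intermediate
21 | 3-chloro-1-(trimethylsilyl)prop-1-yne | C[Si](C)(C)C#CCCl | starting material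
22 | (3-chloro-1-trimethylsilylallenyl)zinc bromide (racemic, configurationally labile) | C[Si](C)(C)C([Zn]Br)=C=CCl | intermediate
23 | anti C6-chloro C7-hydroxy amide | C=C[C@H](O[Si](C)(C)C(C)(C)C)[C@@]1(C)C=CC=C(C)[C@@H]1[C@H](O[Si](CC)(CC)CC)[C@@](O[Si](CC)(CC)CC)([C@@H](O)[C@@H](Cl)C#C[Si](C)(C)C)[C@@H](C)C(=O)N(C)C | intermediate
24 | γ-lactone 8,9-diol with ring A diene | C=C[C@H](O[Si](C)(C)C(C)(C)C)[C@@]1(C)C=CC=C(C)[C@@H]1[C@H](O)[C@]2(O)[C@@H](C)C(=O)O[C@H]2[C@@H](Cl)C#C[Si](C)(C)C | intermediate
25 | 8,9,11,12-tetraol | C=C[C@H](O[Si](C)(C)C(C)(C)C)[C@@]1(C)C=C[C@@H](O)[C@@](C)(O)[C@@H]1[C@H](O)[C@]2(O)[C@@H](C)C(=O)O[C@H]2[C@@H](Cl)C#C[Si](C)(C)C | intermediate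
26 | 13,14-epoxy tetraol | C=C[C@H](O[Si](C)(C)C(C)(C)C)[C@@]1(C)[C@H]3O[C@H]3[C@@H](O)[C@@](C)(O)[C@@H]1[C@H](O)[C@]2(O)[C@@H](C)C(=O)O[C@H]2[C@@H](Cl)C#C[Si](C)(C)C | intermediate
27 | 9,12-diacetate | C=C[C@H](O[Si](C)(C)C(C)(C)C)[C@@]1(C)[C@H]3O[C@H]3[C@@H](OC(C)=O)[C@@](C)(O)[C@@H]1[C@H](OC(C)=O)[C@]2(O)[C@@H](C)C(=O)O[C@H]2[C@@H](Cl)C#C[Si](C)(C)C | intermediate
28 | C2 alcohol, terminal alkyne | C=C[C@H](O)[C@@]1(C)[C@H]3O[C@H]3[C@@H](OC(C)=O)[C@@](C)(O)[C@@H]1[C@H](OC(C)=O)[C@]2(O)[C@@H](C)C(=O)O[C@H]2[C@@H](Cl)C#C | intermediate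
29 | C2 butyrate enyne (open isomer of the target) | C=C[C@H](OC(=O)CCC)[C@@]1(C)[C@H]3O[C@H]3[C@@H](OC(C)=O)[C@@](C)(O)[C@@H]1[C@H](OC(C)=O)[C@]2(O)[C@@H](C)C(=O)O[C@H]2[C@@H](Cl)C#C | intermediate
30 | triene with C5(=C16H2)–C4H=CH2 butadiene | C=C[C@H](OC(=O)CCC)[C@@]1(C)[C@H]3O[C@H]3[C@@H](OC(C)=O)[C@@](C)(O)[C@@H]1[C@H](OC(C)=O)[C@]2(O)[C@@H](C)C(=O)O[C@H]2[C@@H](Cl)C(=C)C=C | intermediate
31 | CNP0114058.1 | C=C1/C=C\[C@H](OC(=O)CCC)[C@@]2(C)[C@H]3O[C@H]3[C@@H](OC(C)=O)[C@@](C)(O)[C@@H]2[C@H](OC(C)=O)[C@]2(O)[C@@H](C)C(=O)O[C@H]2[C@H]1Cl | target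

Total step count: 22. Longest linear sequence: 22 steps (1 → 31).

Steps most likely to fail

1. Step 22.
What may go wrong: intermolecular metathesis may outrun closure of the strained ten-membered ring, ethylene may reopen it, or the free tertiary hydroxyls may bind ruthenium so that the reaction stalls at the triene.
Fallback: a conformational lock by two temporary dioxolane rings, which also masks all hydroxyls. It sets out from 26. 2-Methoxypropene/PPTS would tie O-8/O-9 and O-11/O-12 into the bis-acetonide F1. Buffered TBAF would give the C2 alcohol F2, and butyric anhydride/DMAP the butyrate F3. The same ethylene-relayed enyne metathesis would pass through the triene F4 to the locked macrocycle F5. Aqueous acetic acid would release the macrocyclic tetraol F6, and Ac2O/DMAP/pyridine would acetylate O-9 and O-12 to rejoin the route at 31.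

2. Step 15.
What may go wrong: facial selectivity at an aldehyde with a fully substituted α-carbon may be poor, or the zinc carbenoid may decompose before it adds.
Fallback: reagent-controlled epoxidation followed by ring opening. It sets out from 20. The ylide from the S-(3-trimethylsilylprop-2-ynyl)sulfonium salt of enantiopure isothiocineole (LiHMDS, THF, −78 °C) would give the trans alkynyl epoxide F7, with the aldehyde face chosen by the sulfide. LiCl/AcOH in THF would then open it at the propargylic C6 with inversion and rejoin the route at 23.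

3. Step 13.
What may go wrong: the strongly basic amide enolate may enolise the ketone, the aldolate may undergo retro-aldol cleavage, or control at C17 may be poor.
Fallback: a non-basic Lewis-acid aldol. It sets out from 16. A Mukaiyama aldol addition of (E)-1-methoxy-1-(trimethylsilyloxy)prop-1-ene with BF3·OEt2 (CH2Cl2, −78 °C; non-chelating, Felkin–Anh) would give the hydroxy ester F8. TESOTf/2,6-lutidine would give the silyl ether F9, and Swern oxidation of the primary silyl ether the aldehyde F10. The chloroallenylzinc addition would give the chlorohydrin ester F11, and TsOH·H2O in wet THF would desilylate and lactonise with loss of methanol to rejoin the route at 24.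

Further compounds
F1 | step 22 | 8,9:11,12-bis-acetonide of 26 | C=C[C@H](O[Si](C)(C)C(C)(C)C)[C@@]1(C)[C@H]3O[C@H]3[C@H]4OC(C)(C)O[C@@]4(C)[C@@H]1[C@@H]5OC(C)(C)O[C@]56[C@@H](C)C(=O)O[C@H]6[C@@H](Cl)C#C[Si](C)(C)C
F2 | step 22 | bis-acetonide C2 alcohol, terminal alkyne | C=C[C@H](O)[C@@]1(C)[C@H]3O[C@H]3[C@H]4OC(C)(C)O[C@@]4(C)[C@@H]1[C@@H]5OC(C)(C)O[C@]56[C@@H](C)C(=O)O[C@H]6[C@@H](Cl)C#C
F3 | step 22 | bis-acetonide C2 butyrate enyne | C=C[C@H](OC(=O)CCC)[C@@]1(C)[C@H]3O[C@H]3[C@H]4OC(C)(C)O[C@@]4(C)[C@@H]1[C@@H]5OC(C)(C)O[C@]56[C@@H](C)C(=O)O[C@H]6[C@@H](Cl)C#C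
F4 | step 22 | bis-acetonide triene | C=C[C@H](OC(=O)CCC)[C@@]1(C)[C@H]3O[C@H]3[C@H]4OC(C)(C)O[C@@]4(C)[C@@H]1[C@@H]5OC(C)(C)O[C@]56[C@@H](C)C(=O)O[C@H]6[C@@H](Cl)C(=C)C=C
F5 | step 22 | bis-acetonide macrocycle (ring B closed, 3Z) | C=C1/C=C\[C@H](OC(=O)CCC)[C@@]2(C)[C@H]3O[C@H]3[C@H]4OC(C)(C)O[C@@]4(C)[C@@H]2[C@@H]5OC(C)(C)O[C@]56[C@@H](C)C(=O)O[C@H]6[C@H]1Cl
F6 | step 22 | 9,12-dideacetyl target (macrocyclic tetraol) | C=C1/C=C\[C@H](OC(=O)CCC)[C@@]2(C)[C@H]3O[C@H]3[C@@H](O)[C@@](C)(O)[C@@H]2[C@H](O)[C@]2(O)[C@@H](C)C(=O)O[C@H]2[C@H]1Cl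
F7 | step 15 | trans C6,C7 alkynyl epoxide amide | C=C[C@H](O[Si](C)(C)C(C)(C)C)[C@@]1(C)C=CC=C(C)[C@@H]1[C@H](O[Si](CC)(CC)CC)[C@@](O[Si](CC)(CC)CC)([C@H]4O[C@@H]4C#C[Si](C)(C)C)[C@@H](C)C(=O)N(C)C
F8 | step 13 | C8 hydroxy methyl ester | C=C[C@H](O[Si](C)(C)C(C)(C)C)[C@@]1(C)C=CC=C(C)[C@@H]1[C@H](O[Si](CC)(CC)CC)[C@@](O)(CO[Si](CC)(CC)CC)[C@@H](C)C(=O)OC
F9 | step 13 | O-8 TES methyl ester | C=C[C@H](O[Si](C)(C)C(C)(C)C)[C@@]1(C)C=CC=C(C)[C@@H]1[C@H](O[Si](CC)(CC)CC)[C@@](O[Si](CC)(CC)CC)(CO[Si](CC)(CC)CC)[C@@H](C)C(=O)OC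
F10 | step 13 | C7 aldehyde methyl ester | C=C[C@H](O[Si](C)(C)C(C)(C)C)[C@@]1(C)C=CC=C(C)[C@@H]1[C@H](O[Si](CC)(CC)CC)[C@@](O[Si](CC)(CC)CC)(C=O)[C@@H](C)C(=O)OC
F11 | step 13 | anti chlorohydrin methyl ester | C=C[C@H](O[Si](C)(C)C(C)(C)C)[C@@]1(C)C=CC=C(C)[C@@H]1[C@H](O[Si](CC)(CC)CC)[C@@](O[Si](CC)(CC)CC)([C@@H](O)[C@@H](Cl)C#C[Si](C)(C)C)[C@@H](C)C(=O)OC
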